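**Retrosynthetic overview**

- Each ring is numbered C1 (C–OH), C2 (side-chain carbon), C3 and C4 (CH), C5 (C–CH3), C6 (biaryl carbon). The strategy rests on the unit O–C1–C6–C6'–C1'–O across the biaryl bond, which is a masked 1,4-diketone, and on C2 carrying no hydrogen.
- Disconnection 1: both arenes are traced back to cyclohex-2-enones (C1=O, C2=C3). The crowded C6–C6' aryl–aryl bond then becomes an sp3–sp3 bond, made by oxidative homocoupling of the C6 enolate of a 5-methyl-2-alkylcyclohex-2-enone; double aromatisation (bis-silyl dienol ether, DDQ) and desilylation follow.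
- Disconnection 2: the monomer ring comes from acyclic pieces. (S)-Citronellal supplies C1, C2, the (S)-centre and the whole side chain; ethyl diazoacetate supplies C6 with a temporary ester; crotonaldehyde supplies C5(CH3)–C4–C3. Bond C6–C5 is made by Michael addition, bond C2–C3 by aldol condensation, and the ester is removed by Krapcho reaction.
- Order of ring events: each six-membered ring is closed in the monomer, two monomers are joined at C6/C6', and both rings are aromatised together at the end.

Key step: step 5

Assumption: the structure carries no descriptor for the biaryl axis, so the (S,S)-biphenol is taken as the target whatever the sense of the axis; the two atropisomers are diastereomers and could be parted by chromatography if one is wanted.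

**Route**

Step 1
Reactants: 1 (S)-citronellal [(3S)-3,7-dimethyloct-6-enal]; 2 ethyl diazoacetate
Product: 3 ethyl (5S)-5,9-dimethyl-3-oxodec-8-enoate
Conditions: SnCl2 (10 mol%), CH2Cl2, rt, slow addition of 2
Reagents that add atoms: none
Why: Roskamp homologation, in which SnCl2 (divalent tin) activates the aldehyde, the diazo carbon adds and a 1,2-hydride shift with loss of N2 gives the β-keto ester without base, so the stereocenter (β to the carbonyl) is untouched and the weak catalytic Lewis acid should leave the trisubstituted alkene alone.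

Step 2
Reactants: 3 ethyl (5S)-5,9-dimethyl-3-oxodec-8-enoate; 4 (E)-crotonaldehyde
Product: 5 ethyl (5S)-5,9-dimethyl-3-oxo-2-(4-oxobutan-2-yl)dec-8-enoate (mixture of diastereomers at the two new centres)
Conditions: Et3N (0.2 equiv), MeCN, 0 °C to rt; crude product used directly
Reagents that add atoms: none
Why: Michael addition of the doubly activated methylene C6 to the β-carbon of the enal under catalytic amine base forms the C6–C5 bond, and the two new centres (C5, C6) are left uncontrolled because both end up sp2 in the arene.

Step 3
Reactants: 5 ethyl (5S)-5,9-dimethyl-3-oxo-2-(4-oxobutan-2-yl)dec-8-enoate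
Product: 7 ethyl 6-methyl-3-[(2S)-6-methylhept-5-en-2-yl]-2-oxocyclohex-3-ene-1-carboxylate (mixture at ring C5/C6), via aldol adduct 6 (not isolated)
Conditions: piperidine (0.2 equiv), AcOH (0.2 equiv), toluene, 80 °C, MgSO4
Reagents that add atoms: none
Why: Intramolecular aldol condensation under amine–carboxylic acid catalysis, in which the ketone α-methylene C2 is the only nucleophilic carbon that can reach the aldehyde C3 through a six-membered ring, and loss of water from aldol 6 gives the conjugated C2=C3 enone while the weak acid spares the side-chain alkene and the remote (S)-centre.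

Step 4
Reactants: 7 ethyl 6-methyl-3-[(2S)-6-methylhept-5-en-2-yl]-2-oxocyclohex-3-ene-1-carboxylate
Product: 8 5-methyl-2-[(2S)-6-methylhept-5-en-2-yl]cyclohex-2-en-1-one (mixture at C5)
Conditions: LiCl (3 equiv), H2O (2 equiv), DMSO, 140 °C
Reagents that add atoms: none
Why: Krapcho dealkoxycarbonylation, in which LiCl in wet DMSO promotes cleavage of the β-keto ester and loss of CO2 (net hydrolysis–decarboxylation with release of ethanol) under near-neutral conditions, so the enone, the side-chain alkene and the stereocenter are not affected.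

Step 5
Reactants: 8 5-methyl-2-[(2S)-6-methylhept-5-en-2-yl]cyclohex-2-en-1-one (two molecules)
Product: 10 6,6'-dimethyl-3,3'-bis[(2S)-6-methylhept-5-en-2-yl]-[1,1'-bi(cyclohexane)]-3,3'-diene-2,2'-dione (the C6–C6' dimer; mixture of diastereomers at C5, C6, C5', C6', carried on unseparated), via lithium dienolate 9 (not isolated)
Conditions: LiN(i-Pr)2 (1.1 equiv), THF, −78 °C; then FeCl3 (1.2 equiv), DMF, −78 °C to rt
Reagents that add atoms: none
Why: LiN(i-Pr)2 removes a C6 hydrogen under kinetic control to give the cross-conjugated lithium dienolate 9; C2 has no hydrogen, and the γ-hydrogens at C4 are not touched at −78 °C. FeCl3 (trivalent iron) takes one electron from 9, and the α-keto radical so formed (spin on C6 and oxygen) dimerises, or is captured by a second enolate and oxidised once more, to give the C6–C6' σ-bond of a 1,4-diketone. The closest known reaction type is the oxidative homocoupling of kinetic lithium enolates of 2,5-disubstituted cyclohex-2-enones at C6 with FeCl3 in DMF or with CuCl2. No ring is closed in this step. The new centres C6 and C6' are formed without control on purpose, since they and C5, C5' all become sp2 on aromatisation, so every diastereomer converges on one constitution. The selectivity required is for C6 over C4 and over oxygen; it is secured by kinetic α'-deprotonation of an enone whose other α-carbon is fully substituted and by the absence of spin density at C4 in the cross-conjugated radical, while the coupling carbons are secondary sp3 centres flanked only by a methyl-bearing neighbour.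

Step 6
Reactants: 10 6,6'-dimethyl-3,3'-bis[(2S)-6-methylhept-5-en-2-yl]-[1,1'-bi(cyclohexane)]-3,3'-diene-2,2'-dione
Product: 12 6,6'-dimethyl-3,3'-bis[(2S)-6-methylhept-5-en-2-yl]-2,2'-bis(trimethylsilyloxy)-1,1'-bi(cyclohexa-1,3-dien-1-yl), via dipotassium bis-dienolate 11 (not isolated)
Conditions: KN(SiMe3)2 (3 equiv), THF, −78 °C; then Me3SiCl (4 equiv), Et3N, −78 to 0 °C; non-aqueous work-up, used crude
Reagents that add atoms: chlorotrimethylsilane, C[Si](C)(C)Cl
Why: Silyl enol ether formation by enolisation of both enone carbonyls with the hindered amide base and O-silylation of the potassium enolates; any enolisation toward C4 instead of C6 would still leave a diene two hydrogens short of the same arene, so the site of deprotonation is immaterial.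

Step 7
Reactants: 12 6,6'-dimethyl-3,3'-bis[(2S)-6-methylhept-5-en-2-yl]-2,2'-bis(trimethylsilyloxy)-1,1'-bi(cyclohexa-1,3-dien-1-yl)
Product: 13 6,6'-dimethyl-3,3'-bis[(2S)-6-methylhept-5-en-2-yl]-2,2'-bis(trimethylsilyloxy)-1,1'-biphenyl
Conditions: DDQ (2.1 equiv), 2,6-lutidine (3 equiv), CH2Cl2, 0 °C to rt
Reagents that add atoms: none
Why: Oxidative aromatisation by DDQ dehydrogenation, in which hydride abstraction from a ring sp3 C–H gives a silyloxy-stabilised cyclohexadienyl cation that loses the neighbouring proton; the gain of aromaticity should make the ring positions far more reactive than the side-chain allylic C–H bonds or the C–H at the (S)-centres, the lutidine buffers the acidic hydroquinone, and the transient ring stereocenters vanish here.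

Step 8
Reactants: 13 6,6'-dimethyl-3,3'-bis[(2S)-6-methylhept-5-en-2-yl]-2,2'-bis(trimethylsilyloxy)-1,1'-biphenyl
Product: 14 6,6'-dimethyl-3,3'-bis[(2S)-6-methylhept-5-en-2-yl]-[1,1'-biphenyl]-2,2'-diol (target)
Conditions: K2CO3 (0.3 equiv), MeOH, rt; then aq NH4Cl
Reagents that add atoms: none
Why: Base-catalysed methanolysis of aryl trimethylsilyl ethers (desilylation) is fast even at crowded phenols and touches nothing else, giving the free biphenol with both (S)-centres as brought in from 1.

**Compound list**

1 | (S)-citronellal, (3S)-3,7-dimethyloct-6-enal | CC(C)=CCC[C@H](C)CC=O | starting material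
2 | ethyl diazoacetate | CCOC(=O)C=[N+]=[N-] | starting material
3 | ethyl (5S)-5,9-dimethyl-3-oxodec-8-enoate | CC(C)=CCC[C@H](C)CC(=O)CC(=O)OCC | intermediate
4 | (E)-crotonaldehyde | C/C=C/C=O | starting material
5 | ethyl (5S)-5,9-dimethyl-3-oxo-2-(4-oxobutan-2-yl)dec-8-enoate | CC(C)=CCC[C@H](C)CC(=O)C(C(=O)OCC)C(C)CC=O | intermediate
6 | ethyl 4-hydroxy-6-methyl-3-[(2S)-6-methylhept-5-en-2-yl]-2-oxocyclohexane-1-carboxylate (aldol adduct) | CC(C)=CCC[C@H](C)C1C(O)CC(C)C(C(=O)OCC)C1=O | intermediate
7 | ethyl 6-methyl-3-[(2S)-6-methylhept-5-en-2-yl]-2-oxocyclohex-3-ene-1-carboxylate | CC(C)=CCC[C@H](C)C1=CCC(C)C(C(=O)OCC)C1=O | intermediate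
8 | 5-methyl-2-[(2S)-6-methylhept-5-en-2-yl]cyclohex-2-en-1-one | CC(C)=CCC[C@H](C)C1=CCC(C)CC1=O | intermediate
9 | lithium 3-methyl-6-[(2S)-6-methylhept-5-en-2-yl]cyclohexa-1,5-dien-1-olate (cross-conjugated dienolate of 8) | CC(C)=CCC[C@H](C)C1=CCC(C)C=C1[O-].[Li+] | intermediate
10 | 6,6'-dimethyl-3,3'-bis[(2S)-6-methylhept-5-en-2-yl]-[1,1'-bi(cyclohexane)]-3,3'-diene-2,2'-dione | CC(C)=CCC[C@H](C)C1=CCC(C)C(C1=O)C1C(C)CC=C([C@@H](C)CCC=C(C)C)C1=O | intermediate
11 | dipotassium bis(dienolate) of 10 | CC(C)=CCC[C@H](C)C1=CCC(C)C(=C1[O-])C1=C([O-])C([C@@H](C)CCC=C(C)C)=CCC1C.[K+].[K+] | intermediate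
12 | 6,6'-dimethyl-3,3'-bis[(2S)-6-methylhept-5-en-2-yl]-2,2'-bis(trimethylsilyloxy)-1,1'-bi(cyclohexa-1,3-dien-1-yl) | CC(C)=CCC[C@H](C)C1=CCC(C)C(=C1O[Si](C)(C)C)C1=C(O[Si](C)(C)C)C([C@@H](C)CCC=C(C)C)=CCC1C | intermediate
13 | 6,6'-dimethyl-3,3'-bis[(2S)-6-methylhept-5-en-2-yl]-2,2'-bis(trimethylsilyloxy)-1,1'-biphenyl | CC(C)=CCC[C@H](C)c1ccc(C)c(-c2c(C)ccc([C@@H](C)CCC=C(C)C)c2O[Si](C)(C)C)c1O[Si](C)(C)C | intermediate
14 | 6,6'-dimethyl-3,3'-bis[(2S)-6-methylhept-5-en-2-yl]-[1,1'-biphenyl]-2,2'-diol | CC(C)=CCC[C@H](C)c1ccc(C)c(-c2c(C)ccc([C@@H](C)CCC=C(C)C)c2O)c1O | target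

**Step count**

Total steps: 8. Longest linear sequence: 8 steps (from 1 to 14; the dimerisation uses two molecules of the same intermediate).

**Steps most likely to fail**

1. Step 5 (oxidative homocoupling). The enolate may be chlorinated at C6 or simply re-protonated after oxidation instead of coupling, or the bimolecular union of two hindered radicals next to the C5 methyl may be slow, leaving monomer. Fallback (from 8, back at 10): the two enolates are tethered on silicon so that the C6–C6' bond forms intramolecularly. Compound 8 is deprotonated with LiN(i-Pr)2 in THF at −78 °C and quenched with Me2SiCl2 (0.5 equiv) to give the dimethylsilyl bis(dienol ether) F1. Oxidation of F1 with (NH4)2Ce(NO3)6 and NaHCO3 in MeCN at −10 °C should give diketone 10 with loss of the silicon tether. No chloride donor is present and the coupling no longer depends on two free species meeting.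

2. Step 7 (double dehydrogenation with DDQ). Hydride abstraction at the crowded ring positions may be slow, so that DDQ attacks the side-chain allylic positions or the C–H of the (S)-centres, or one ring may aromatise and the second lag behind. Fallback (from 12, back at 14, bypassing 13 and step 8): Saegusa–Ito dehydrogenation with Pd(OAc)2 (divalent palladium, 2.2 equiv) in MeCN at rt. Palladation of each silyl enol ether at C6 and β-hydride elimination toward C5 should give the bis(cyclohexa-2,5-dienone) F2, the keto tautomer of the biphenol, which enolises to 14 on work-up. This changes the mechanism from hydride abstraction to an organometallic elimination that cannot touch remote C–H bonds.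

3. Step 3 (aldol ring closure). C-cyclisation at the β-branched methylene C2 may be outrun by retro-Michael cleavage or by O-cyclisation of the enol onto the aldehyde followed by dehydration to a pyran. Fallback (from 3, back at 8): the ring is closed by a Claisen-type acylation instead of an aldol, through a 1,3-dione.
   - Compound 3 and ethyl crotonate with NaOEt in EtOH at reflux should give the Michael diester F3, which cyclises in the same pot (C2 onto the terminal ester) to the dione ester F4.
   - Saponification with aqueous NaOH, then mild acidification (citric acid, 50 °C), removes the ester and gives the 2-substituted 5-methylcyclohexane-1,3-dione F5.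
   - F5 is symmetric in constitution, so O-methylation (Me2SO4, K2CO3, acetone) gives a single vinylogous ester F6.
   - Reduction with i-Bu2AlH in toluene at −78 °C gives the allylic alcohol F7, and brief treatment with dilute HCl in THF at 0 °C hydrolyses the enol ether with allylic transposition to the enone 8.

**Further compounds**

F1 | step 5 | bis{[3-methyl-6-[(2S)-6-methylhept-5-en-2-yl]cyclohexa-1,5-dien-1-yl]oxy}dimethylsilane | CC(C)=CCC[C@H](C)C1=CCC(C)C=C1O[Si](C)(C)OC1=CC(C)CC=C1[C@@H](C)CCC=C(C)C
F2 | step 7 | 6,6'-dimethyl-3,3'-bis[(2S)-6-methylhept-5-en-2-yl]-[1,1'-bi(cyclohexane)]-3,3',6,6'-tetraene-2,2'-dione (bis-dienone keto tautomer of 14) | CC(C)=CCC[C@H](C)C1=CCC(C)=C(C1=O)C1=C(C)CC=C([C@@H](C)CCC=C(C)C)C1=O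
F3 | step 3 | diethyl 2-[(3S)-3,7-dimethyloct-6-enoyl]-3-methylpentanedioate | CC(C)=CCC[C@H](C)CC(=O)C(C(=O)OCC)C(C)CC(=O)OCC
F4 | step 3 | ethyl 6-methyl-3-[(2S)-6-methylhept-5-en-2-yl]-2,4-dioxocyclohexane-1-carboxylate | CC(C)=CCC[C@H](C)C1C(=O)CC(C)C(C(=O)OCC)C1=O
F5 | step 3 | 5-methyl-2-[(2S)-6-methylhept-5-en-2-yl]cyclohexane-1,3-dione | CC(C)=CCC[C@H](C)C1C(=O)CC(C)CC1=O
F6 | step 3 | 3-methoxy-5-methyl-2-[(2S)-6-methylhept-5-en-2-yl]cyclohex-2-en-1-one | CC(C)=CCC[C@H](C)C1=C(OC)CC(C)CC1=O
F7 | step 3 | 3-methoxy-5-methyl-2-[(2S)-6-methylhept-5-en-2-yl]cyclohex-2-en-1-ol | CC(C)=CCC[C@H](C)C1=C(OC)CC(C)CC1O
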